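Target decays. The question is how much of it outlasts the warm end of a flask.

| flask | starting material | reagent | temperature | remark | time |
|---|---|---|---|---|---|
| Friday's | 0.050 M | 1.3 equiv | 20 °C | run made earlier |  |
| Tuesday's | 0.050 M | 0.87 equiv | 31 °C | run made earlier |  |
| Wednesday's | 0.050 M | 2 equiv | 20 °C | run made earlier |  |
| alder | 0.050 M (fed, over 15 min) | 1.30 equiv | 25 °C | all else is in the flask from the start; the feed brings no volume worth counting | 20 min |
| oak | 0.050 M | 1.30 equiv (in portions, 2, over 15 min) | 25 °C | first portion at the start, last at 15 min | 20 min |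
| maple | 0.050 M (fed, over 15 min) | 1.30 equiv |  | the addition at 5 °C, then warmed to 25 °C; the feed brings no volume worth counting | 20 min |
| larch | 0.050 M | 1.30 equiv (fed, over 15 min) | 25 °C | all else is in the flask from the start; the feed brings no volume worth counting | 20 min |
| ash | 0.050 M | 1.30 equiv |  | everything together at the start at 5 °C, warmed to 25 °C at 15 min | 20 min |

| run | time / min | target / % |
|---|---|---|
| Friday's | 1.00 | 27.0 |
| Friday's | 1.50 | 26.9 |
| Friday's | 2.50 | 24.0 |
| Friday's | 4.00 | 21.3 |
| Friday's | 8.00 | 14.1 |
| Friday's | 12.0 | 9.4 |
| Tuesday's | 2.00 | 11.6 |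
| Tuesday's | 3.00 | 7.5 |
| Tuesday's | 5.00 | 4.2 |
| Tuesday's | 8.00 | 1.8 |
| Tuesday's | 15.0 | 0 |
| Tuesday's | 25.0 | 0 |
| Wednesday's | 4.00 | 28.9 |
| Wednesday's | 8.00 | 19.2 |
| Wednesday's | 12.0 | 13.2 |
| Wednesday's | 15.0 | 9.7 |
| Wednesday's | 20.0 | 5.8 |
| Wednesday's | 25.0 | 3.5 |

(standard deviation of a reading: 0.3 percentage points)



- which flask leads in amount of target, in percent of the starting material charged ("all alike" within 1.5 percentage points) (alder / oak / maple / larch / ash / all alike)
- how much target is there at the end, in percent of the starting material charged: alder
- how much target is there at the end, in percent of the starting material charged: oak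
- how much target is there at the end, in percent of the starting material charged: maple
- how much target is there at the end, in percent of the starting material charged: larch
- how much target is there at the end, in percent of the starting material charged: ash

Friday's target falls at a rate constant k of 0.102 min⁻¹ with 1.3 equiv of reagent. Wednesday's falls at 0.101 min⁻¹ with 2 equiv. These readings match, so the fall reads as first-order, like a plain time constant. Tuesday's gives 0.311 min⁻¹ at 31 °C with 0.87 equiv. Assuming that the change is temperature's and that ln k is straight in temperature, the estimate of k is 0.169 min⁻¹ at 25 °C and 0.0225 min⁻¹ at 5 °C. Integrating the first-order loss from 15 min to 20 min at 25 °C gives exp(−kΔt) = 0.429. This is the warm survival W, the share of the target standing at 15 min that still stands at 20 min if nothing else touches it.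

The ledger is written here for ash, which has 1.30 equiv of reagent, so starting material is taken as the limiting reagent, counting one reagent to one starting material. It assumes that ash forms target as Friday's run did, and at once. Friday's fall, run back to time zero, credits 32.1 % of the starting material to target. The ledger books the other 67.9 % outside target. The cold stretch keeps a share of 0.714 and so debits 9.18 %. The warm stretch debits 13.1 %. The books close on an estimate of 9.81 % as target in ash.

The forecast names maple and gives alder 4.7 %, oak 0.7 %, maple 11.7 %, larch 0.1 % and ash 10.6 %, holding that “the cold protects target”. Its ash figure stands above the ledger's.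

The simulation puts ash in front at 9.03 %, with maple at 5.87 %, oak at 2.96 %, larch at 2.38 % and alder at 0.345 %.

    starting material + 2 reagent → side product A (k = 0.0580 M⁻² s⁻¹, Ea = 41.0 kJ mol⁻¹)
    target → over-reaction product (k = 0.00310 s⁻¹, Ea = 92.0 kJ mol⁻¹)
    2 reagent → self-condensation product (k = 0.0530 M⁻¹ s⁻¹, Ea = 50.0 kJ mol⁻¹)
    starting material + target → side product B (k = 0.610 M⁻¹ s⁻¹, Ea = 45.0 kJ mol⁻¹)
    starting material + reagent → target (k = 0.340 M⁻¹ s⁻¹, Ea = 47.0 kJ mol⁻¹)
    (constants at 25 °C)

Maple holds 17.6 % of target at 15.0 min, which W turns into 7.55 %, and 5.87 % stands at 20.0 min. Alder holds 1.82 % at 15.0 min, which W turns into 0.781 %, and 0.345 % stands at 20.0 min. In alder at 1.24 min, starting material + target → side product B uses target at 0.46 of the rate of target → over-reaction product, so more slowly. At 20.0 min, with 31.4 % of starting material still in alder, it runs faster, at 3.1 times that rate.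

(All runs were computed for an exercise.)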